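**Strategy.** Numbering: lactone O1, C2–C6; side chain C1'–C10'. Carbons C3'–C8' carry oxygen at C4', C6' and C8' in a 1,3,5 pattern with C4'/C6' syn, which is the imprint of an all-cis cyclohexanetriol ring. The route therefore rests on cutting C3'–C8' of a meso cis-3,5-bis(silyloxy)cyclohexanone, made from phloroglucinol, by an enantioselective Baeyer–Villiger oxidation. This one operation breaks the mirror symmetry and fixes C4' and C6' absolutely. It delivers an oxepan-2-one with two different ends: acyl C8' for the phenethyl ketone and CH2–O C3' for alkynylation. An ethynyl dihydropyran from a hetero-Diels–Alder reaction supplies C2–C6 and C1'–C2'. Directed reduction sets C8', and semi-hydrogenation sets the Z-alkene.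

Key step: step 4

Assumption: the sense of induction of the two chiral catalysts (steps 4 and 7) is taken by analogy with simpler substrates; both ligand antipodes are accessible, so the one that gives the drawn enantiomer is used. TBS = tert-butyldimethylsilyl; primed locants are those of the target side chain.

Step 1
Reactants: 1 phloroglucinol (benzene-1,3,5-triol)
Product: 2 all-cis-cyclohexane-1,3,5-triol (r-1,c-3,c-5; achiral)
Conditions: H2 (80 bar), 5% Rh/Al2O3, EtOH, 60 °C; recrystallisation
Reagents that add atoms: none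
Why: Heterogeneous catalytic arene hydrogenation delivers all hydrogens to the face adsorbed on the metal, so the three carbinol carbons should come out all-cis, and rhodium on alumina keeps C–O hydrogenolysis low.

Step 2
Reactants: 2 all-cis-cyclohexane-1,3,5-triol
Product: 3 all-cis-3,5-bis(tert-butyldimethylsilyloxy)cyclohexan-1-ol (meso)
Conditions: TBSCl (2.0 equiv), imidazole, DMF, 0 °C to rt; mono- and tris-ethers separated and recycled
Reagents that add atoms: tert-butyldimethylsilyl chloride (TBSCl), CC(C)(C)[Si](C)(C)Cl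
Why: Silyl ether protection of three equivalent equatorial hydroxyls is statistical but clean and is stopped at two by stoichiometry; TBS is kept because it does not chelate, tolerates peracid and organometallics and leaves with HF, and no stereocentre is touched.

Step 3
Reactants: 3 all-cis-3,5-bis(tert-butyldimethylsilyloxy)cyclohexan-1-ol
Product: 4 (3R,5S)-3,5-bis(tert-butyldimethylsilyloxy)cyclohexan-1-one (cis, meso)
Conditions: (n-Pr)4N[RuO4] (5 mol %), NMO, 4 Å MS, CH2Cl2, rt
Reagents that add atoms: none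
Why: The Ley–Griffith oxidation converts the secondary alcohol into the ketone under essentially neutral conditions, which should avoid beta-elimination of the two silyloxy groups.

Step 4
Reactants: 4 (3R,5S)-3,5-bis(tert-butyldimethylsilyloxy)cyclohexan-1-one
Product: 6 (4R,6S)-4,6-bis(tert-butyldimethylsilyloxy)oxepan-2-one, via Criegee adduct 5 (not isolated)
Conditions: Sc(OTf)3 (10 mol %), ligand L1 (10 mol %; C2-symmetric N,N'-dioxide of the propane-1,3-diyl-bridged bis(pipecolic acid 2,6-diisopropylanilide)), m-CPBA (1.2 equiv), EtOAc, −20 °C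
Reagents that add atoms: 3-chloroperoxybenzoic acid (m-CPBA), O=C(OO)c1cccc(Cl)c1
Why: Ketone 4, activated on the ligand-bound trivalent scandium centre, adds the peracid to give Criegee adduct 5, in which the ring CH2 held antiperiplanar to the O–O bond moves from C8' to oxygen as 3-chlorobenzoate leaves; this is the catalytic asymmetric Baeyer–Villiger desymmetrisation established for meso 3,5-disubstituted and prochiral 4-substituted cyclohexanones. The oxepan-2-one ring arises by ring expansion and not by cyclisation: the 1,2-shift inserts one oxygen into the six-membered carbocycle (O–C3' made, C3'–C8' broken). No bond at C4' or C6' changes, so their syn relation is that of step 1, while their absolute configuration (6S and 4R in 6) follows only from which enantiotopic CH2 migrates, namely the one next to the S-configured carbinol carbon of 4, and this is controlled by the chiral ligand sphere. Enantiotopic-group selection is thus the one selectivity needed; the substrate supports it because the two equatorial, non-chelating OTBS groups lock a single chair and put their bulk on the two flanks the catalyst has to distinguish, and regioselectivity is no issue since both candidates are CH2 groups of equal migratory aptitude. The low temperature and the only weakly acidic medium should spare the silyl ethers and hold back beta-elimination.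

Step 5
Reactants: 6 (4R,6S)-4,6-bis(tert-butyldimethylsilyloxy)oxepan-2-one
Product: 7 (3R,5S)-3,5-bis(tert-butyldimethylsilyloxy)-6-hydroxy-N-methoxy-N-methylhexanamide
Conditions: MeNH(OMe)·HCl, AlMe3, CH2Cl2, 0 °C to rt; aq. potassium sodium tartrate
Reagents that add atoms: N,O-dimethylhydroxylamine hydrochloride, CNOC.Cl
Why: Aluminium-amide aminolysis (Weinreb amide synthesis) opens the seven-membered lactone at the acyl C8'–O bond without free base, so neither beta-elimination nor silyl migration from O4' to the freed O3' should intervene, and both stereocentres stay untouched.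

Step 6
Reactants: 8 ethynyltrimethylsilane
Product: 10 3-(trimethylsilyl)prop-2-ynal, via lithium (trimethylsilyl)acetylide 9 (not isolated)
Conditions: n-BuLi, THF, −78 °C; DMF, −78 to 0 °C; inverse quench into cold 1 M HCl
Reagents that add atoms: N,N-dimethylformamide (DMF), CN(C)C=O
Why: Formylation of a lithium acetylide with DMF gives the ynal, and the inverse acidic quench keeps liberated dimethylamine from adding to the triple bond.

Step 7
Reactants: 10 3-(trimethylsilyl)prop-2-ynal; 11 (E)-1-methoxybuta-1,3-diene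
Product: 12 (2R,6S)-2-methoxy-6-[(trimethylsilyl)ethynyl]-5,6-dihydro-2H-pyran (2,6-cis; lactone numbering)
Conditions: [CrCl(L2)] (5 mol %; L2 = dianion of the Schiff base of (1S,2R)-1-aminoindan-2-ol and 3-(1-adamantyl)-2-hydroxy-5-methylbenzaldehyde), 4 Å MS, neat, rt
Reagents that add atoms: none
Why: In this catalytic asymmetric hetero-Diels–Alder reaction of a mono-oxygenated diene with an ynal, the unsubstituted diene terminus bonds to the formyl carbon and the methoxy-bearing carbon to oxygen through an endo transition state (2,6-cis), while the tridentate ligand on trivalent chromium leaves only the Si face of the aldehyde open and so sets C6 as S.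

Step 8
Reactants: 12 (2R,6S)-2-methoxy-6-[(trimethylsilyl)ethynyl]-5,6-dihydro-2H-pyran
Product: 13 (2R,6S)-6-ethynyl-2-methoxy-5,6-dihydro-2H-pyran
Conditions: K2CO3 (cat.), MeOH, 0 °C to rt; careful concentration (volatile)
Reagents that add atoms: none
Why: Base-catalysed protodesilylation of the alkynylsilane proceeds under conditions to which the methyl acetal and C6 are inert.

Step 9
Reactants: 7 (3R,5S)-3,5-bis(tert-butyldimethylsilyloxy)-6-hydroxy-N-methoxy-N-methylhexanamide
Product: 14 (2S,4R)-2,4-bis(tert-butyldimethylsilyloxy)-6-[methoxy(methyl)amino]-6-oxohexyl trifluoromethanesulfonate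
Conditions: Tf2O (1.1 equiv), 2,6-lutidine, CH2Cl2, −78 °C; cold aqueous wash, short silica plug, used at once
Reagents that add atoms: trifluoromethanesulfonic anhydride (Tf2O), O=S(=O)(OS(=O)(=O)C(F)(F)F)C(F)(F)F
Why: Triflate formation at the unhindered primary alcohol is complete within minutes at −78 °C, faster than activation of the weakly nucleophilic N-methoxyamide, and the cold, immediately used triflate has little time to be attacked by its own O6' silyl ether.

Step 10
Reactants: 13 (2R,6S)-6-ethynyl-2-methoxy-5,6-dihydro-2H-pyran; 14 (2S,4R)-2,4-bis(tert-butyldimethylsilyloxy)-6-[methoxy(methyl)amino]-6-oxohexyl trifluoromethanesulfonate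
Product: 16 (3R,5R)-3,5-bis(tert-butyldimethylsilyloxy)-N-methoxy-8-[(2S,6R)-6-methoxy-3,6-dihydro-2H-pyran-2-yl]-N-methyloct-7-ynamide, via lithium acetylide 15 (not isolated)
Conditions: 13 (1.1 equiv), n-BuLi, THF, −78 °C; added dropwise to 14 in THF/DMPU, −78 to −40 °C
Reagents that add atoms: none
Why: SN2 alkylation of a lithium acetylide with a primary triflate runs at −78 °C, where acetylides add only sluggishly to N-methoxy-N-methylamides, so slow addition of near-stoichiometric 15 should form C2'–C3' selectively; C4' takes no part, and its descriptor changes from S to R only through CIP priorities.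

Step 11
Reactants: 16 (3R,5R)-3,5-bis(tert-butyldimethylsilyloxy)-N-methoxy-8-[(2S,6R)-6-methoxy-3,6-dihydro-2H-pyran-2-yl]-N-methyloct-7-ynamide; 17 (2-bromoethyl)benzene
Product: 19 (5R,7R)-5,7-bis(tert-butyldimethylsilyloxy)-10-[(2S,6R)-6-methoxy-3,6-dihydro-2H-pyran-2-yl]-1-phenyldec-9-yn-3-one, via 2-phenylethylmagnesium bromide 18 (not isolated)
Conditions: 17, Mg, THF, rt; then 16, THF, 0 °C; aq. NH4Cl
Reagents that add atoms: none
Why: In the Weinreb ketone synthesis the N-methoxy chelate holds the Grignard addition at the mono-adduct stage until work-up, so the C8' ketone forms without over-addition while the acetal, internal alkyne and silyl ethers are inert.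

Step 12
Reactants: 19 (5R,7R)-5,7-bis(tert-butyldimethylsilyloxy)-10-[(2S,6R)-6-methoxy-3,6-dihydro-2H-pyran-2-yl]-1-phenyldec-9-yn-3-one
Product: 21 (6S)-6-[(4R,6R)-4,6-bis(tert-butyldimethylsilyloxy)-8-oxo-10-phenyldec-1-yn-1-yl]-5,6-dihydro-2H-pyran-2-one, via lactol 20 (not isolated)
Conditions: PPTS, acetone/H2O, rt; extractive work-up; then MnO2, CH2Cl2, rt
Reagents that add atoms: water, O
Why: Mild acid hydrolysis of the allylic mixed acetal gives lactol 20, which MnO2 oxidises as an allylic hemiacetal to the conjugated lactone (allylic oxidation) without affecting the ketone, alkyne, silyl ethers or C6.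

Step 13
Reactants: 21 (6S)-6-[(4R,6R)-4,6-bis(tert-butyldimethylsilyloxy)-8-oxo-10-phenyldec-1-yn-1-yl]-5,6-dihydro-2H-pyran-2-one
Product: 22 (6S)-6-[(4R,6R)-4,6-dihydroxy-8-oxo-10-phenyldec-1-yn-1-yl]-5,6-dihydro-2H-pyran-2-one
Conditions: 48% aq. HF, MeCN, 0 °C to rt
Reagents that add atoms: none
Why: Acidic fluoride desilylation removes both secondary TBS ethers without the basic medium that would invite retro-aldol cleavage, beta-elimination or opening of the base-sensitive 6-alkynyl lactone.

Step 14
Reactants: 22 (6S)-6-[(4R,6R)-4,6-dihydroxy-8-oxo-10-phenyldec-1-yn-1-yl]-5,6-dihydro-2H-pyran-2-one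
Product: 23 (6S)-6-[(4R,6S,8R)-4,6,8-trihydroxy-10-phenyldec-1-yn-1-yl]-5,6-dihydro-2H-pyran-2-one
Conditions: Me4NBH(OAc)3, MeCN/AcOH (1:1), −30 °C
Reagents that add atoms: none
Why: In the Evans–Saksena reduction the C6' hydroxyl displaces acetate on boron and hydride is delivered internally through a chair in which the phenethyl group avoids the axial acetate, so C8' should form anti to C6' (8'R); the reagent leaves the lactone, enoate and alkyne alone, and any O4'–C8' hemiketal stays in acid-mediated equilibrium with the open ketone.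

Step 15
Reactants: 23 (6S)-6-[(4R,6S,8R)-4,6,8-trihydroxy-10-phenyldec-1-yn-1-yl]-5,6-dihydro-2H-pyran-2-one
Product: 24 (6S)-6-[(1Z,4R,6S,8R)-4,6,8-trihydroxy-10-phenyldec-1-en-1-yl]-5,6-dihydro-2H-pyran-2-one (target)
Conditions: H2 (1 atm), Pd/CaCO3–Pb(OAc)2, quinoline, EtOAc, rt; stopped after one equivalent of H2
Reagents that add atoms: none
Why: Lindlar semi-hydrogenation adds H2 in a syn fashion on the poisoned palladium surface, giving the Z-alkene C1'=C2', and the alkyne binds far more strongly than the C3=C4 enoate, which should remain.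

**Compound list**

1 | phloroglucinol | Oc1cc(O)cc(O)c1 | starting material
2 | all-cis-cyclohexane-1,3,5-triol | O[C@@H]1C[C@H](O)C[C@H](O)C1 | intermediate
3 | all-cis-3,5-bis(tert-butyldimethylsilyloxy)cyclohexan-1-ol | O[C@@H]1C[C@H](O[Si](C)(C)C(C)(C)C)C[C@H](O[Si](C)(C)C(C)(C)C)C1 | intermediate
4 | (3R,5S)-3,5-bis(tert-butyldimethylsilyloxy)cyclohexan-1-one (meso) | O=C1C[C@H](O[Si](C)(C)C(C)(C)C)C[C@H](O[Si](C)(C)C(C)(C)C)C1 | intermediate
5 | Criegee adduct, 1-hydroxy-cis-3,5-bis(tert-butyldimethylsilyloxy)cyclohexyl 3-chloroperoxybenzoate | OC1(OOC(=O)c2cccc(Cl)c2)C[C@H](O[Si](C)(C)C(C)(C)C)C[C@H](O[Si](C)(C)C(C)(C)C)C1 | intermediate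
6 | (4R,6S)-4,6-bis(tert-butyldimethylsilyloxy)oxepan-2-one | O=C1C[C@H](O[Si](C)(C)C(C)(C)C)C[C@H](O[Si](C)(C)C(C)(C)C)CO1 | intermediate
7 | (3R,5S)-3,5-bis(tert-butyldimethylsilyloxy)-6-hydroxy-N-methoxy-N-methylhexanamide | CON(C)C(=O)C[C@H](O[Si](C)(C)C(C)(C)C)C[C@H](O[Si](C)(C)C(C)(C)C)CO | intermediate
8 | ethynyltrimethylsilane | C#C[Si](C)(C)C | starting material
9 | lithium (trimethylsilyl)acetylide | [Li]C#C[Si](C)(C)C | intermediate
10 | 3-(trimethylsilyl)prop-2-ynal | O=CC#C[Si](C)(C)C | intermediate
11 | (E)-1-methoxybuta-1,3-diene | CO/C=C/C=C | starting material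
12 | (2R,6S)-2-methoxy-6-[(trimethylsilyl)ethynyl]-5,6-dihydro-2H-pyran | CO[C@H]1C=CC[C@@H](C#C[Si](C)(C)C)O1 | intermediate
13 | (2R,6S)-6-ethynyl-2-methoxy-5,6-dihydro-2H-pyran | CO[C@H]1C=CC[C@@H](C#C)O1 | intermediate
14 | (2S,4R)-2,4-bis(tert-butyldimethylsilyloxy)-6-[methoxy(methyl)amino]-6-oxohexyl trifluoromethanesulfonate | CON(C)C(=O)C[C@H](O[Si](C)(C)C(C)(C)C)C[C@H](O[Si](C)(C)C(C)(C)C)COS(=O)(=O)C(F)(F)F | intermediate
15 | lithium acetylide of 13 | CO[C@H]1C=CC[C@@H](C#C[Li])O1 | intermediate
16 | (3R,5R)-3,5-bis(tert-butyldimethylsilyloxy)-N-methoxy-8-[(2S,6R)-6-methoxy-3,6-dihydro-2H-pyran-2-yl]-N-methyloct-7-ynamide | CO[C@H]1C=CC[C@@H](C#CC[C@@H](O[Si](C)(C)C(C)(C)C)C[C@@H](O[Si](C)(C)C(C)(C)C)CC(=O)N(C)OC)O1 | intermediate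
17 | (2-bromoethyl)benzene | BrCCc1ccccc1 | starting material
18 | 2-phenylethylmagnesium bromide | Br[Mg]CCc1ccccc1 | intermediate
19 | (5R,7R)-5,7-bis(tert-butyldimethylsilyloxy)-10-[(2S,6R)-6-methoxy-3,6-dihydro-2H-pyran-2-yl]-1-phenyldec-9-yn-3-one | CO[C@H]1C=CC[C@@H](C#CC[C@@H](O[Si](C)(C)C(C)(C)C)C[C@@H](O[Si](C)(C)C(C)(C)C)CC(=O)CCc2ccccc2)O1 | intermediate
20 | lactol of 19 (2-hydroxy-5,6-dihydro-2H-pyran, anomer mixture) | OC1C=CC[C@@H](C#CC[C@@H](O[Si](C)(C)C(C)(C)C)C[C@@H](O[Si](C)(C)C(C)(C)C)CC(=O)CCc2ccccc2)O1 | intermediate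
21 | (6S)-6-[(4R,6R)-4,6-bis(tert-butyldimethylsilyloxy)-8-oxo-10-phenyldec-1-yn-1-yl]-5,6-dihydro-2H-pyran-2-one | O=C1C=CC[C@@H](C#CC[C@@H](O[Si](C)(C)C(C)(C)C)C[C@@H](O[Si](C)(C)C(C)(C)C)CC(=O)CCc2ccccc2)O1 | intermediate
22 | (6S)-6-[(4R,6R)-4,6-dihydroxy-8-oxo-10-phenyldec-1-yn-1-yl]-5,6-dihydro-2H-pyran-2-one | O=C1C=CC[C@@H](C#CC[C@@H](O)C[C@@H](O)CC(=O)CCc2ccccc2)O1 | intermediate
23 | (6S)-6-[(4R,6S,8R)-4,6,8-trihydroxy-10-phenyldec-1-yn-1-yl]-5,6-dihydro-2H-pyran-2-one | O=C1C=CC[C@@H](C#CC[C@@H](O)C[C@@H](O)C[C@H](O)CCc2ccccc2)O1 | intermediate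
24 | (6S)-6-[(1Z,4R,6S,8R)-4,6,8-trihydroxy-10-phenyldec-1-en-1-yl]-5,6-dihydro-2H-pyran-2-one | O=C1C=CC[C@@H](/C=C\C[C@@H](O)C[C@@H](O)C[C@H](O)CCc2ccccc2)O1 | target

**Step count.** There are 15 steps in total. The longest linear sequence is 12 steps from phloroglucinol (steps 1–5 and 9–15). The alkyne branch (steps 6–8) has 3 steps.

**Steps most likely to fail**

1. **Step 4.** The catalyst may discriminate poorly between the two enantiotopic methylene groups. The Lewis acid may also strip silyl groups or trigger beta-elimination before oxygen insertion.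
 - The fallback sets out from 4 and returns at 7. It breaks the symmetry by proton abstraction instead of oxygen insertion.
 - Lithium bis[(S)-1-phenylethyl]amide (or its antipode) and LiCl, with Me3SiCl present from the start, in THF at −100 °C should trap the enolate before it can eliminate. The product is the silyl enol ether (3S,5R)-3,5-bis(tert-butyldimethylsilyloxy)-1-(trimethylsilyloxy)cyclohex-1-ene F1.
 - Ozonolysis (O3, CH2Cl2/MeOH, −78 °C) with NaBH4 work-up cleaves the same C3'–C8' bond. It gives (3R,5S)-3,5-bis(tert-butyldimethylsilyloxy)-6-hydroxyhexanoic acid F2.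
 - Carbodiimide coupling (EDC·HCl, MeNH(OMe)·HCl, N-methylmorpholine, CH2Cl2) then leads to 7.

2. **Step 10.** The acetylide may add competitively to the N-methoxy-N-methylamide. The triflate may also be lost through internal attack by the O6' silyl ether or through elimination.
 - The fallback sets out from 7 and returns at 19. It removes the acyl group from play before the C2'–C3' bond is made.
 - Amide 7 and Grignard reagent 18 (2.5 equiv, THF, 0 °C) should give (5R,7S)-5,7-bis(tert-butyldimethylsilyloxy)-8-hydroxy-1-phenyloctan-3-one F3.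
 - NaBH4 in MeOH gives 5,7-bis(tert-butyldimethylsilyloxy)-1-phenyloctane-3,8-diol F4. It forms as a C8' epimer mixture, which is of no consequence.
 - Tf2O and 2,6-lutidine at −78 °C, followed in the same flask by Et3SiOTf, give the primary triflate with a C8' triethylsilyl ether F5.
 - Acetylide 15 in THF/DMPU at −78 °C gives the coupled alkyne F6.
 - PPTS in MeOH at 0 °C removes only the triethylsilyl group. At most it epimerises C2, which is erased in step 12. The product is the C8' alcohol F7.
 - Dess–Martin periodinane oxidises F7 to 19.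

3. **Step 15.** Hydrogenation may run past the alkene stage, saturate the enoate, or cleave the activated C6–O bond by hydrogenolysis on a polar, unprotected substrate.
 - The fallback sets out from 19 and returns at 24. The alkyne is semi-reduced while the ring is still an acetal, so no conjugated lactone, acyloxy leaving group or free hydroxyl is present. The directed reduction then becomes the last step.
 - H2, Pd/CaCO3–Pb(OAc)2 and quinoline in hexane/EtOAc should give the (Z)-alkenyl acetal ketone F8.
 - PPTS in acetone/H2O gives the (Z)-alkenyl lactol F9.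
 - MnO2 gives the (Z)-alkenyl bis-silyl keto lactone F10.
 - Aqueous HF in MeCN gives the (Z)-alkenyl dihydroxy keto lactone F11.
 - Me4NBH(OAc)3 in MeCN/AcOH at −30 °C gives 24.

**Further compounds**

F1 | step 4 | (3S,5R)-3,5-bis(tert-butyldimethylsilyloxy)-1-(trimethylsilyloxy)cyclohex-1-ene | C[Si](C)(C)OC1=C[C@@H](O[Si](C)(C)C(C)(C)C)C[C@@H](O[Si](C)(C)C(C)(C)C)C1
F2 | step 4 | (3R,5S)-3,5-bis(tert-butyldimethylsilyloxy)-6-hydroxyhexanoic acid | O=C(O)C[C@H](O[Si](C)(C)C(C)(C)C)C[C@H](O[Si](C)(C)C(C)(C)C)CO
F3 | step 10 | (5R,7S)-5,7-bis(tert-butyldimethylsilyloxy)-8-hydroxy-1-phenyloctan-3-one | O=C(CCc1ccccc1)C[C@H](O[Si](C)(C)C(C)(C)C)C[C@H](O[Si](C)(C)C(C)(C)C)CO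
F4 | step 10 | 5,7-bis(tert-butyldimethylsilyloxy)-1-phenyloctane-3,8-diol (C4' and C6' as in 7, C8' epimers) | OC(CCc1ccccc1)C[C@H](O[Si](C)(C)C(C)(C)C)C[C@H](O[Si](C)(C)C(C)(C)C)CO
F5 | step 10 | 2,4-bis(tert-butyldimethylsilyloxy)-8-phenyl-6-(triethylsilyloxy)octyl trifluoromethanesulfonate | CC[Si](CC)(CC)OC(CCc1ccccc1)C[C@H](O[Si](C)(C)C(C)(C)C)C[C@H](O[Si](C)(C)C(C)(C)C)COS(=O)(=O)C(F)(F)F
F6 | step 10 | coupled alkyne, C8' triethylsilyl ether analogue of 19 | CO[C@H]1C=CC[C@@H](C#CC[C@@H](O[Si](C)(C)C(C)(C)C)C[C@@H](O[Si](C)(C)C(C)(C)C)CC(CCc2ccccc2)O[Si](CC)(CC)CC)O1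
F7 | step 10 | C8' alcohol analogue of 19 (C8' epimers) | CO[C@H]1C=CC[C@@H](C#CC[C@@H](O[Si](C)(C)C(C)(C)C)C[C@@H](O[Si](C)(C)C(C)(C)C)CC(O)CCc2ccccc2)O1
F8 | step 15 | (Z)-alkenyl acetal ketone (1'Z analogue of 19) | CO[C@H]1C=CC[C@@H](/C=C\C[C@@H](O[Si](C)(C)C(C)(C)C)C[C@@H](O[Si](C)(C)C(C)(C)C)CC(=O)CCc2ccccc2)O1
F9 | step 15 | (Z)-alkenyl lactol (1'Z analogue of 20, anomer mixture) | OC1C=CC[C@@H](/C=C\C[C@@H](O[Si](C)(C)C(C)(C)C)C[C@@H](O[Si](C)(C)C(C)(C)C)CC(=O)CCc2ccccc2)O1
F10 | step 15 | (Z)-alkenyl bis-silyl keto lactone (1'Z analogue of 21) | O=C1C=CC[C@@H](/C=C\C[C@@H](O[Si](C)(C)C(C)(C)C)C[C@@H](O[Si](C)(C)C(C)(C)C)CC(=O)CCc2ccccc2)O1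
F11 | step 15 | (Z)-alkenyl dihydroxy keto lactone (1'Z analogue of 22) | O=C1C=CC[C@@H](/C=C\C[C@@H](O)C[C@@H](O)CC(=O)CCc2ccccc2)O1
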